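Ring B of the drimane core (C5–C6–C7–C8–C9–C10, drimane numbering; C11 is the OCH2 carbon) is a cyclohexene that carries all three stereocentres and whose C7=C8 bond lies opposite the C5–C10 fusion bond. It is therefore made by a Diels–Alder reaction that forms C5–C6 and C9–C10. Because a ring A cycloalkene could only give a cis-decalin, ring A is absent in the precursor: an acyclic (E)-2-methyl enal carrying the C4 gem-dimethyl methyl ketone adds to an (E)-3-methylpentadienyl silyl ether under chiral Lewis acid catalysis. One operation closes ring B and sets C5, C9 and C10. Aldol condensation then closes ring A, and a late Mitsunobu reaction attaches umbelliferone.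

Key step: step 5

Remark: drimane numbering is used throughout (ring A: C1–C5 and C10; ring B: C5–C10; C11 is the OCH2 carbon). 4-Hydroxy-3,3-dimethylbutan-2-one, 2-(triphenylphosphoranylidene)propanal, (2E)-3-methylpent-2-en-4-yn-1-ol and umbelliferone are assumed to be purchasable.

Step 1
Reactants: 1 4-hydroxy-3,3-dimethylbutan-2-one
Product: 2 2,2-dimethyl-3-oxobutanal
Conditions: Dess–Martin periodinane (DMP), CH2Cl2, 0 °C → rt; product distilled carefully or carried on as a concentrated solution
Reagents that add atoms: none
Why: Dess–Martin oxidation of a primary neopentyl alcohol should stop at the aldehyde, and the quaternary α-carbon rules out enolisation or self-aldol reaction of the β-keto aldehyde.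

Step 2
Reactants: 2 2,2-dimethyl-3-oxobutanal; 3 2-(triphenylphosphoranylidene)propanal
Product: 4 (2E)-2,4,4-trimethyl-5-oxohex-2-enal
Conditions: toluene, 100 °C
Reagents that add atoms: none
Why: Wittig olefination with a stabilised formyl ylide should attack only the aldehyde (the α-quaternary ketone is far less electrophilic) and give the (E)-2-methyl enal, whose geometry later encodes the trans H5/C10-methyl relation.

Step 3
Reactants: 5 (2E)-3-methylpent-2-en-4-yn-1-ol
Product: 6 {[(2E)-3-methylpent-2-en-4-yn-1-yl]oxy}tri(propan-2-yl)silane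
Conditions: TIPSCl, imidazole, CH2Cl2, 0 °C → rt
Reagents that add atoms: chlorotri(propan-2-yl)silane (TIPSCl), CC(C)[Si](Cl)(C(C)C)C(C)C
Why: Imidazole-assisted silylation of a primary allylic alcohol is routine, and the bulky TIPS ether is chosen to withstand the Lewis acid of step 5 and the base of step 6.

Step 4
Reactants: 6 {[(2E)-3-methylpent-2-en-4-yn-1-yl]oxy}tri(propan-2-yl)silane
Product: 7 {[(2E)-3-methylpenta-2,4-dien-1-yl]oxy}tri(propan-2-yl)silane
Conditions: H2 (1 atm, one equivalent taken up), Pd on CaCO3 poisoned with Pb(OAc)2, quinoline, hexane, rt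
Reagents that add atoms: none
Why: Lindlar semihydrogenation should reduce the terminal conjugated alkyne to the vinyl group and leave the (E)-trisubstituted alkene untouched, giving the diene with C11 on the outside of its s-cis form.

Step 5
Reactants: 4 (2E)-2,4,4-trimethyl-5-oxohex-2-enal; 7 {[(2E)-3-methylpenta-2,4-dien-1-yl]oxy}tri(propan-2-yl)silane
Product: 8 (1S,2R,6R)-1,3-dimethyl-6-(2-methyl-3-oxobutan-2-yl)-2-({[tri(propan-2-yl)silyl]oxy}methyl)cyclohex-3-ene-1-carbaldehyde
Conditions: 7 (2 equiv), (S)-3,3-diphenyl-1-(2-methylphenyl)tetrahydro-1H,3H-pyrrolo[1,2-c][1,3,2]oxazaborole (20 mol%), AlBr3 (16 mol%), CH2Cl2, −78 → −20 °C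
Reagents that add atoms: none
Why: The AlBr3-activated oxazaborolidine binds the formyl oxygen of 4 (s-trans enal) and a concerted, asynchronous [4+2] cycloaddition with the s-cis diene 7 follows, C5–C6 (enal β-carbon to the unsubstituted diene terminus) forming ahead of C9–C10; the closest known reaction type is the chiral oxazaborolidinium-catalysed Diels–Alder reaction of 2-methyl-substituted enals with alkyl-substituted butadienes. Ring B is closed in the [4+2] mode, suprafacially on both partners, and the C7=C8 bond arises from the central bond of the diene. The trans relation of H5 to the C10 methyl group is copied from the (E) geometry of 4, which is why ring A must still be open here (a cyclohexene dienophile could only give the cis-decalin). The cis relation of C11 on C9 to the formyl carbon C1 on C10 comes from the endo position of the formyl group next to the (E)-substituted diene terminus, the arrangement that also keeps the bulky tert-alkyl group exo. The step needs regioselectivity (C6 to C5, C9 to C10), secured by the ortho-directing 1-substituent of the diene and by the β-tert-alkyl group, which can pair only with the unsubstituted terminus C6. It also needs facial selectivity: the catalyst shields one face so that the diene adds to the Re face at C2 of 4, for which the binding model points to the (S)-catalyst, the (R)-antipode being equally available if the sense has to be inverted.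

Step 6
Reactants: 8 (1S,2R,6R)-1,3-dimethyl-6-(2-methyl-3-oxobutan-2-yl)-2-({[tri(propan-2-yl)silyl]oxy}methyl)cyclohex-3-ene-1-carbaldehyde
Product: 10 (4aS,5R,8aR)-1,1,4a,6-tetramethyl-5-({[tri(propan-2-yl)silyl]oxy}methyl)-4a,5,8,8a-tetrahydronaphthalen-2(1H)-one, via β-hydroxy ketone 9 (not isolated)
Conditions: KOH, MeOH, rt → 50 °C
Reagents that add atoms: none
Why: In this intramolecular aldol condensation only the methyl group C2 is enolisable (C4 is quaternary, the aldehyde has no α-hydrogen), so the enolate should close six-membered ring A onto C1 between the trans-disposed C5 and C10 substituents, and E1cB dehydration gives the C1=C2 enone without touching a stereocentre.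

Step 7
Reactants: 10 (4aS,5R,8aR)-1,1,4a,6-tetramethyl-5-({[tri(propan-2-yl)silyl]oxy}methyl)-4a,5,8,8a-tetrahydronaphthalen-2(1H)-one
Product: 11 (4aS,5R,8aR)-1,1,4a,6-tetramethyl-5-({[tri(propan-2-yl)silyl]oxy}methyl)-3,4,4a,5,8,8a-hexahydronaphthalen-2(1H)-one
Conditions: H2 (1 atm), RhCl(PPh3)3 (5 mol%), benzene, rt
Reagents that add atoms: none
Why: Homogeneous catalytic hydrogenation with RhCl(PPh3)3 should saturate the cis-disubstituted C1=C2 bond of the enone much faster than the trisubstituted C7=C8 bond, the selectivity known for 1,2-reduction of steroidal 1,4-dien-3-ones.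

Step 8
Reactants: 11 (4aS,5R,8aR)-1,1,4a,6-tetramethyl-5-({[tri(propan-2-yl)silyl]oxy}methyl)-3,4,4a,5,8,8a-hexahydronaphthalen-2(1H)-one
Product: 12 (4aS,5R,8aR)-5-(hydroxymethyl)-1,1,4a,6-tetramethyl-3,4,4a,5,8,8a-hexahydronaphthalen-2(1H)-one
Conditions: HF·pyridine, THF, 0 °C → rt
Reagents that add atoms: none
Why: Fluoride-mediated desilylation (Si–F bond formation) should free the primary C11 alcohol while leaving the ketone and the C7=C8 alkene unchanged.

Step 9
Reactants: 12 (4aS,5R,8aR)-5-(hydroxymethyl)-1,1,4a,6-tetramethyl-3,4,4a,5,8,8a-hexahydronaphthalen-2(1H)-one; 13 umbelliferone (7-hydroxy-2H-chromen-2-one)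
Product: 14 7-{[(1R,4aR,8aS)-2,5,5,8a-tetramethyl-6-oxo-1,4,4a,5,6,7,8,8a-octahydronaphthalen-1-yl]methoxy}-2H-chromen-2-one (target)
Conditions: PPh3, DIAD, THF, 0 °C → 40 °C
Reagents that add atoms: none
Why: In this Mitsunobu etherification the acidic phenol protonates the betaine and the phenoxide displaces the primary C11 alkoxyphosphonium group by SN2, which forms the aryl ether without touching C9, so its configuration is retained.

Compound list
1 | 4-hydroxy-3,3-dimethylbutan-2-one | CC(=O)C(C)(C)CO | starting material
2 | 2,2-dimethyl-3-oxobutanal | CC(=O)C(C)(C)C=O | intermediate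
3 | 2-(triphenylphosphoranylidene)propanal | CC(C=O)=P(c1ccccc1)(c1ccccc1)c1ccccc1 | starting material
4 | (2E)-2,4,4-trimethyl-5-oxohex-2-enal | O=C/C(C)=C/C(C)(C)C(C)=O | intermediate
5 | (2E)-3-methylpent-2-en-4-yn-1-ol | C#C/C(C)=C/CO | starting material
6 | {[(2E)-3-methylpent-2-en-4-yn-1-yl]oxy}tri(propan-2-yl)silane | C#C/C(C)=C/CO[Si](C(C)C)(C(C)C)C(C)C | intermediate
7 | {[(2E)-3-methylpenta-2,4-dien-1-yl]oxy}tri(propan-2-yl)silane | C=C/C(C)=C/CO[Si](C(C)C)(C(C)C)C(C)C | intermediate
8 | (1S,2R,6R)-1,3-dimethyl-6-(2-methyl-3-oxobutan-2-yl)-2-({[tri(propan-2-yl)silyl]oxy}methyl)cyclohex-3-ene-1-carbaldehyde | CC1=CC[C@@H](C(C)(C)C(C)=O)[C@](C)(C=O)[C@@H]1CO[Si](C(C)C)(C(C)C)C(C)C | intermediate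
9 | (4aS,5R,8aR)-4-hydroxy-1,1,4a,6-tetramethyl-5-({[tri(propan-2-yl)silyl]oxy}methyl)-3,4,4a,5,8,8a-hexahydronaphthalen-2(1H)-one (either configuration at the carbinol carbon, removed on dehydration) | CC1=CC[C@H]2C(C)(C)C(=O)CC(O)[C@]2(C)[C@@H]1CO[Si](C(C)C)(C(C)C)C(C)C | intermediate
10 | (4aS,5R,8aR)-1,1,4a,6-tetramethyl-5-({[tri(propan-2-yl)silyl]oxy}methyl)-4a,5,8,8a-tetrahydronaphthalen-2(1H)-one | CC1=CC[C@H]2C(C)(C)C(=O)C=C[C@]2(C)[C@@H]1CO[Si](C(C)C)(C(C)C)C(C)C | intermediate
11 | (4aS,5R,8aR)-1,1,4a,6-tetramethyl-5-({[tri(propan-2-yl)silyl]oxy}methyl)-3,4,4a,5,8,8a-hexahydronaphthalen-2(1H)-one | CC1=CC[C@H]2C(C)(C)C(=O)CC[C@]2(C)[C@@H]1CO[Si](C(C)C)(C(C)C)C(C)C | intermediate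
12 | (4aS,5R,8aR)-5-(hydroxymethyl)-1,1,4a,6-tetramethyl-3,4,4a,5,8,8a-hexahydronaphthalen-2(1H)-one | CC1=CC[C@H]2C(C)(C)C(=O)CC[C@]2(C)[C@@H]1CO | intermediate
13 | umbelliferone (7-hydroxy-2H-chromen-2-one) | Oc1ccc2ccc(=O)oc2c1 | starting material
14 | 7-{[(1R,4aR,8aS)-2,5,5,8a-tetramethyl-6-oxo-1,4,4a,5,6,7,8,8a-octahydronaphthalen-1-yl]methoxy}-2H-chromen-2-one | CC1=CC[C@H]2C(C)(C)C(=O)CC[C@]2(C)[C@@H]1COc1ccc2ccc(=O)oc2c1 | target

Total step count: 9
Longest linear sequence: 7 steps (from 5 through steps 3–9; the branch from 1 through steps 1, 2 and 5–9 is equally long)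

Steps most likely to fail

Step 5. The cycloaddition may be too slow, because the enal β-carbon is flanked by the quaternary C4 and a quaternary centre is formed at C10. Lewis-acid-induced oligomerisation or ionisation of the diene could then outrun it, and regio- or facial control could erode. The fallback sets out from 4 and comes back at 8, and activates the enal covalently instead of catalytically. Acetalisation of 4 with (2R,4R)-pentane-2,4-diol (PPTS, benzene, water removal; only the aldehyde should react) would give (4E)-5-[(4R,6R)-4,6-dimethyl-1,3-dioxan-2-yl]-3,3-dimethylhex-4-en-2-one F1. TMSOTf in CH2Cl2 at −78 °C should open the acetal to a vinyl oxocarbenium ion, a much stronger dienophile (ionic Diels–Alder reaction of α,β-unsaturated acetals). This ion should add 7 in the same orientation and reclose to the (4R,6R)-4,6-dimethyl-1,3-dioxane acetal of aldehyde 8 F2. The two diastereomers that arise from the two enal faces are separated by chromatography, and aqueous trifluoroacetic acid in CH2Cl2 at 0 °C hydrolyses the wanted one to 8.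

Step 9. The activated alcohol may eliminate toward the allylic H9, giving a conjugated exocyclic diene, in competition with slow substitution at the axial, β-branched C11. The fallback sets out from 12 and comes back at 14, and reverses the polarity so that the C11–O bond is never broken. A palladium-catalysed C–O cross-coupling of alcohol 12 with purchased 7-bromo-2H-chromen-2-one should give 14 directly (Pd(OAc)2, 2-(di-tert-butylphosphino)-3-methoxy-6-methyl-2′,4′,6′-triisopropylbiphenyl, Cs2CO3, toluene, 90 °C).

Step 2. Olefination of the α-quaternary aldehyde by the weakly nucleophilic formyl ylide may stay incomplete, with retro-Claisen-type degradation of the β-keto aldehyde on long heating. The fallback sets out from 2 and comes back at 4, and uses the more nucleophilic ester ylide followed by an adjustment of oxidation state. Ethyl 2-(triphenylphosphoranylidene)propanoate (CH2Cl2, rt) would give ethyl (2E)-2,4,4-trimethyl-5-oxohex-2-enoate F3. Excess iBu2AlH (CH2Cl2, −78 °C) reduces ester and ketone to (2E)-2,4,4-trimethylhex-2-ene-1,5-diol F4. Dess–Martin periodinane then oxidises both hydroxyl groups and returns 4.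

Further compounds
F1 | step 5 | (4E)-5-[(4R,6R)-4,6-dimethyl-1,3-dioxan-2-yl]-3,3-dimethylhex-4-en-2-one | C/C(=C\C(C)(C)C(C)=O)C1O[C@H](C)C[C@@H](C)O1
F2 | step 5 | (4R,6R)-4,6-dimethyl-1,3-dioxane acetal of aldehyde 8 (ring stereocentres as in 8) | CC1=CC[C@@H](C(C)(C)C(C)=O)[C@](C)(C2O[C@H](C)C[C@@H](C)O2)[C@@H]1CO[Si](C(C)C)(C(C)C)C(C)C
F0 | step 9 | none | none
F3 | step 2 | ethyl (2E)-2,4,4-trimethyl-5-oxohex-2-enoate | CCOC(=O)/C(C)=C/C(C)(C)C(C)=O
F4 | step 2 | (2E)-2,4,4-trimethylhex-2-ene-1,5-diol (configuration at C5 immaterial) | OC/C(C)=C/C(C)(C)C(C)O
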